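**Plan**
Retrosynthesis: cut C12–C13 (Negishi coupling with a Z-vinyl iodide), remove the 7α-oxygen (allylic oxidation of C8=C17) and the C18 methyl (methylation of a C19 aldehyde that comes from a C4=C19 methylidene), and invert C2.
The remaining 2β-hydroxy-4(19),8(17)-diene decalin is cut at C2–C3 and C5–C10 in one operation. Ring A is a homoallylic alcohol with an exocyclic carbon on C4 (carbonyl-ene retron), and C10 is a methyl-bearing quaternary carbon β to C2 (conjugate-ene retron). So C3–C4(C19)–C5 is a Me2C=CH– terminus and C10(C20)=C1–C2 is a β-methyl enal.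
Forward: sulcatone enol triflate + propyne → enyne → hydrozirconation and addition to a glycolaldehyde ether → CBS reduction → Johnson–Claisen (C9–C11) → enal. A Me2AlCl cascade then closes ring B and ring A, after which C4, C2, C7 and the side chain are finished.
Stereochemistry: the CBS carbinol is relayed to C9 by the Claisen chair; C9 controls C10 and C5 (chair, trans fusion) and these control C2 in the cascade. C4 comes from methylation anti to the C10 methyl, C7 from axial oxygen delivery, C2 from Mitsunobu inversion, and the C13 geometry from anti-hydroalumination of but-2-yn-1-ol.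

Key step: step 9

Remark: the decalin compounds are described with labdane numbering (C17 = methylidene carbon on C8, C18/C19 = α/β carbons on C4, C20 = methyl on C10) and α/β face descriptors (β = face of the C10 methyl); the acyclic precursors are named systematically.

Step 1
Reactants: 1 6-methylhept-5-en-2-one (sulcatone)
Product: 3 6-methylhepta-1,5-dien-2-yl trifluoromethanesulfonate, via lithium enolate 2 (not isolated)
Conditions: LiN(iPr)2, THF, −78 °C; then PhNTf2, −78 to 0 °C
Reagents that add atoms: N-phenylbis(trifluoromethanesulfonimide), O=S(=O)(N(c1ccccc1)S(=O)(=O)C(F)(F)F)C(F)(F)F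
Why: Kinetic deprotonation by the hindered amide occurs at the methyl group and O-triflation of the enolate gives the terminal enol triflate (standard enol triflate formation).

Step 2
Reactants: 3 6-methylhepta-1,5-dien-2-yl trifluoromethanesulfonate; 4 prop-1-yn-1-ylmagnesium bromide
Product: 6 2-methyl-6-methylidenenon-2-en-7-yne, via prop-1-ynylzinc chloride 5 (not isolated)
Conditions: 4, ZnCl2, THF, 0 °C; then 3, Pd(PPh3)4 (3 mol %), THF, 25 °C
Reagents that add atoms: none
Why: Negishi coupling of the alkynylzinc with the enol triflate under zerovalent palladium should give the conjugated enyne with the 1,1-disubstituted alkene unchanged.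

Step 3
Reactants: 6 2-methyl-6-methylidenenon-2-en-7-yne; 7 (tert-butyldimethylsilyloxy)acetaldehyde
Product: 10 rac-(3E)-1-[(tert-butyldimethylsilyl)oxy]-3,9-dimethyl-5-methylidenedeca-3,8-dien-2-ol, via alkenylzirconocene chloride 8 (not isolated), via alkenylmethylzinc 9 (not isolated)
Conditions: Cp2Zr(H)Cl, CH2Cl2, 25 °C; Me2Zn, toluene, −65 °C; then 7, 0 °C; aq. NH4Cl
Reagents that add atoms: none
Why: syn-Hydrozirconation should place zirconium on the methyl-bearing alkyne carbon remote from the alkene, and zirconium-to-zinc transmetalation followed by 1,2-addition to the aldehyde keeps the alkene geometry, giving the (E)-dienyl carbinol (hydrozirconation–transmetalation–carbonyl addition).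

Step 4
Reactants: 10 rac-dienyl carbinol
Product: 11 (3E)-1-[(tert-butyldimethylsilyl)oxy]-3,9-dimethyl-5-methylidenedeca-3,8-dien-2-one
Conditions: Dess–Martin periodinane, CH2Cl2, 0 °C
Reagents that add atoms: none
Why: Dess–Martin oxidation of the secondary allylic alcohol is neutral and should leave the silyl ether and the diene untouched.

Step 5
Reactants: 11 dienone
Product: 12 (2S,3E)-1-[(tert-butyldimethylsilyl)oxy]-3,9-dimethyl-5-methylidenedeca-3,8-dien-2-ol
Conditions: (S)-2-methyl-CBS-oxazaborolidine (20 mol %), catecholborane, toluene, −78 °C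
Reagents that add atoms: none
Why: Corey–Bakshi–Shibata reduction, in which the α-methyl dienyl group acts as the large and CH2OTBS as the small substituent, so the (S)-catalyst should give the (2S)-alcohol that later controls C9.

Step 6
Reactants: 12 (2S)-dienyl carbinol; 13 triethyl orthoacetate
Product: 15 ethyl (3S,4E)-6-[(tert-butyldimethylsilyl)oxy]-4-methyl-3-(6-methylhepta-1,5-dien-2-yl)hex-4-enoate, via mixed ketene acetal 14 (not isolated)
Conditions: 13 (8 equiv), EtCO2H (cat.), xylene, 135 °C, ethanol distilled off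
Reagents that add atoms: none
Why: Johnson–Claisen rearrangement through a chair transition state with CH2OTBS equatorial should transfer the carbinol chirality to C9 (S), form the C9–C11 bond and give the (E)-trisubstituted C10=C1 alkene.

Step 7
Reactants: 15 silyl ether ester
Product: 16 ethyl (3S,4E)-6-hydroxy-4-methyl-3-(6-methylhepta-1,5-dien-2-yl)hex-4-enoate
Conditions: HF·pyridine, THF/pyridine, 0 °C
Reagents that add atoms: none
Why: Fluoride cleaves the primary allylic silyl ether without touching the ester or the skipped diene.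

Step 8
Reactants: 16 allylic alcohol
Product: 17 ethyl (3S,4E)-4-methyl-3-(6-methylhepta-1,5-dien-2-yl)-6-oxohex-4-enoate
Conditions: MnO2, CH2Cl2, 25 °C
Reagents that add atoms: none
Why: MnO2 oxidises only the allylic alcohol under neutral conditions, so the doubly allylic C9–H should not epimerise and the E geometry is kept.

Step 9
Reactants: 17 enal
Product: 19 ethyl 2β-hydroxy-13,14,15,16,18-pentanorlabda-4(19),8(17)-dien-12-oate, via monocyclic aldehyde 18 (not isolated)
Conditions: Me2AlCl (3.0 equiv), CH2Cl2, −78 to 0 °C; aq. KNaC4H4O6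
Reagents that add atoms: none
Why: Proposed new method: Me2AlCl complexes the enal, the trisubstituted alkene adds through C5 to the β-carbon C10 (attack at the carbonyl carbon would need an eight-membered ring) and the developing C4 cation passes a methyl hydrogen to C1, so ring B closes in a 6-exo conjugate ene reaction to aldehyde 18, whose new isopropenyl group then attacks the complexed aldehyde carbon C2 through its CH2 terminus (C3) in a type 2 carbonyl-ene reaction that closes ring A with both alkene carbons inside the ring. The closest known reactions are the alkylaluminium-chloride-promoted sequential ene annulation of enals with alkenes, the Lewis-acid-induced conjugate addition of alkenes to enals and the type 2 carbonyl-ene cyclisation; what is new is that both events are intramolecular, start from an acyclic β,β-disubstituted enal and create the quaternary C10. C10 and C5 are set in a chair-like closure of ring B in which the C9 side chain, the enal arm and the alkene arm are equatorial and only the methyl is axial, so the existing C9 centre should fix the trans fusion (10β-CH3, 5α-H). C2 is set in the chair closure of ring A, where only an axial, aluminium-bound oxygen can reach the methyl hydrogen on C4, which should give the 2β-alcohol and the 4(19)-methylidene. The step needs conjugate rather than carbonyl attack in the first event, which ring size secures, and it needs the aldehyde to ignore the C8 methylidene, which the E geometry of the enal and then the equatorial position of the CH2CHO arm secure.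

Step 10
Reactants: 19 bicyclic homoallylic alcohol
Product: 20 ethyl 4β,19-epoxy-2β-hydroxy-13,14,15,16,18-pentanorlabd-8(17)-en-12-oate
Conditions: VO(acac)2 (5 mol %), t-BuOOH, toluene, 25 °C
Reagents that add atoms: tert-butyl hydroperoxide, CC(C)(C)OO
Why: Hydroxyl-directed vanadium-catalysed epoxidation, in which the axial 2β-alkoxide should deliver oxygen to the β-face of the 1,3-related C4(19) methylidene only and leave the undirected C8(17) methylidene.

Step 11
Reactants: 20 epoxy alcohol
Product: 21 ethyl 4β,19-epoxy-2α-(4-methoxyphenoxy)-13,14,15,16,18-pentanorlabd-8(17)-en-12-oate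
Conditions: 4-methoxyphenol, PPh3, iPrO2C–N=N–CO2iPr, toluene, 0 to 40 °C
Reagents that add atoms: 4-methoxyphenol, COc1ccc(O)cc1
Why: Mitsunobu etherification, in which the axial 2β-alkoxyphosphonium ion is displaced by phenoxide from the open α-face with inversion, setting the equatorial 2α-oxygen of the target and protecting it as an oxidatively removable aryl ether.

Step 12
Reactants: 21 epoxy aryl ether
Product: 22 ethyl 2α-(4-methoxyphenoxy)-19-oxo-13,14,15,16,18-pentanorlabd-8(17)-en-12-oate (C4 epimers)
Conditions: BF3·OEt2, CH2Cl2, −78 °C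
Reagents that add atoms: none
Why: Meinwald rearrangement, in which the spiro-epoxide opens at the tertiary C4 and a 1,2-hydride shift from C19 gives the C4 carbaldehyde (its C4 configuration is irrelevant because it is enolised next).

Step 13
Reactants: 22 aldehyde
Product: 24 ethyl 2α-(4-methoxyphenoxy)-19-oxo-13,14,15,16-tetranorlabd-8(17)-en-12-oate, via potassium enolate 23 (not isolated)
Conditions: KOtBu (1.2 equiv), MeI, THF, −20 to 0 °C
Reagents that add atoms: iodomethane, CI
Why: The more acidic aldehyde α-hydrogen is removed in preference to the ester α-hydrogens and the exocyclic enolate should be C-methylated from the α-face, anti to the axial C10 methyl, which sets C4 with the methyl (C18) equatorial and the formyl group (C19) axial.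

Step 14
Reactants: 24 quaternary aldehyde ester
Product: 25 2α-(4-methoxyphenoxy)-13,14,15,16-tetranorlabd-8(17)-ene-12,19-diol
Conditions: LiAlH4, THF, 0 °C
Reagents that add atoms: none
Why: LiAlH4 reduces the neopentyl aldehyde and the ethyl ester in one operation while the aryl ether and the alkene are inert.

Step 15
Reactants: 25 diol
Product: 26 2α-(4-methoxyphenoxy)-13,14,15,16-tetranorlabd-8(17)-ene-7α,12,19-triol
Conditions: SeO2 (0.5 equiv), t-BuOOH, CH2Cl2, 25 °C
Reagents that add atoms: selenium dioxide, O=[Se]=O; tert-butyl hydroperoxide, CC(C)(C)OO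
Why: Riley allylic oxidation of the only alkene, in which the ene step at C17 should take the axial C7 hydrogen in preference to the hindered C9 methine and the [2,3]-shift return oxygen to C7 along the axial α-direction, restoring the C8(17) methylidene.

Step 16
Reactants: 26 triol
Product: 27 12-iodo-2α-(4-methoxyphenoxy)-13,14,15,16-tetranorlabd-8(17)-ene-7α,19-diol
Conditions: I2 (1.1 equiv), PPh3, imidazole, CH2Cl2, 0 °C
Reagents that add atoms: iodine, II
Why: Appel-type iodination should discriminate the unhindered primary C12 alcohol from the neopentyl C19 and the hindered secondary allylic C7 alcohols.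

Step 17
Reactants: 27 iodo diol
Product: 28 12-iodo-2α-(4-methoxyphenoxy)-13,14,15,16-tetranorlabd-8(17)-ene-7α,19-diyl diacetate
Conditions: Ac2O, Et3N, DMAP (cat.), CH2Cl2, 0 to 25 °C
Reagents that add atoms: acetic anhydride, CC(=O)OC(C)=O
Why: DMAP-catalysed acetylation esterifies the axial allylic C7 and the neopentyl C19 hydroxyls while the C2 oxygen is masked as the aryl ether.

Step 18
Reactants: 29 but-2-yn-1-ol
Product: 31 (2Z)-3-iodobut-2-en-1-ol, via cyclic alkenylalanate 30 (not isolated)
Conditions: NaAlH2(OCH2CH2OMe)2, THF, 0 to 25 °C; then I2, −78 °C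
Reagents that add atoms: iodine, II
Why: Alkoxide-directed anti-hydroalumination places aluminium on C3 cis to the CH2O group and iodinolysis with retention gives the (Z)-vinyl iodide that fixes the C13 geometry.

Step 19
Reactants: 31 (2Z)-3-iodobut-2-en-1-ol
Product: 32 (2Z)-3-iodobut-2-en-1-yl acetate
Conditions: Ac2O, pyridine, CH2Cl2, 0 °C
Reagents that add atoms: acetic anhydride, CC(=O)OC(C)=O
Why: Routine acetylation of a primary allylic alcohol.

Step 20
Reactants: 28 iodo diacetate; 32 (2Z)-3-iodobut-2-en-1-yl acetate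
Product: 34 (13Z)-2α-(4-methoxyphenoxy)labda-8(17),13-diene-7α,15,19-triyl triacetate, via alkylzinc iodide 33 (not isolated)
Conditions: Zn dust (activated by BrCH2CH2Br and Me3SiCl), DMA, 40 °C; then 32, PdCl2(dppf) (5 mol %), THF, 25 °C
Reagents that add atoms: none
Why: Zinc insertion into the primary iodide tolerates the acetates and Negishi coupling with the vinyl iodide proceeds with retention of the Z geometry, oxidative addition into the C–I bond being expected to be much faster than ionisation of the two hindered allylic acetates.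

Step 21
Reactants: 34 aryl ether triacetate
Product: 35 (13Z)-2α-hydroxylabda-8(17),13-diene-7α,15,19-triyl triacetate (CNP0139627.2)
Conditions: (NH4)2Ce(NO3)6, MeCN/H2O (4:1), 0 °C
Reagents that add atoms: none
Why: Oxidative cleavage of the 4-methoxyphenyl ether releases the 2α-alcohol with retention (the C2–O bond is not broken) and should leave the acetates and both alkenes intact.

**Compound list**
1 | 6-methylhept-5-en-2-one (sulcatone) | CC(=O)CCC=C(C)C | starting material
2 | lithium 6-methylhepta-1,5-dien-2-olate | [Li+].[O-]C(=C)CCC=C(C)C | intermediate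
3 | 6-methylhepta-1,5-dien-2-yl trifluoromethanesulfonate | C=C(CCC=C(C)C)OS(=O)(=O)C(F)(F)F | intermediate
4 | prop-1-yn-1-ylmagnesium bromide | CC#C[Mg]Br | starting material
5 | chloro(prop-1-yn-1-yl)zinc | CC#C[Zn]Cl | intermediate
6 | 2-methyl-6-methylidenenon-2-en-7-yne | CC#CC(=C)CCC=C(C)C | intermediate
7 | (tert-butyldimethylsilyloxy)acetaldehyde | O=CCO[Si](C)(C)C(C)(C)C | starting material
8 | chlorobis(cyclopentadienyl)[(2E)-8-methyl-4-methylidenenona-2,7-dien-2-yl]zirconium | C/C(=C\C(=C)CCC=C(C)C)[Zr](Cl)(C1C=CC=C1)C1C=CC=C1 | intermediate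
9 | methyl[(2E)-8-methyl-4-methylidenenona-2,7-dien-2-yl]zinc | C/C(=C\C(=C)CCC=C(C)C)[Zn]C | intermediate
10 | rac-(3E)-1-[(tert-butyldimethylsilyl)oxy]-3,9-dimethyl-5-methylidenedeca-3,8-dien-2-ol | CC(C)=CCCC(=C)/C=C(\C)C(O)CO[Si](C)(C)C(C)(C)C | intermediate
11 | (3E)-1-[(tert-butyldimethylsilyl)oxy]-3,9-dimethyl-5-methylidenedeca-3,8-dien-2-one | CC(C)=CCCC(=C)/C=C(\C)C(=O)CO[Si](C)(C)C(C)(C)C | intermediate
12 | (2S,3E)-1-[(tert-butyldimethylsilyl)oxy]-3,9-dimethyl-5-methylidenedeca-3,8-dien-2-ol | CC(C)=CCCC(=C)/C=C(\C)[C@H](O)CO[Si](C)(C)C(C)(C)C | intermediate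
13 | triethyl orthoacetate | CC(OCC)(OCC)OCC | starting material
14 | 1-ethoxyvinyl ether (mixed ketene acetal) of 12 | C=C(OCC)O[C@H](CO[Si](C)(C)C(C)(C)C)/C(C)=C/C(=C)CCC=C(C)C | intermediate
15 | ethyl (3S,4E)-6-[(tert-butyldimethylsilyl)oxy]-4-methyl-3-(6-methylhepta-1,5-dien-2-yl)hex-4-enoate | CC(C)=CCCC(=C)[C@H](CC(=O)OCC)/C(C)=C/CO[Si](C)(C)C(C)(C)C | intermediate
16 | ethyl (3S,4E)-6-hydroxy-4-methyl-3-(6-methylhepta-1,5-dien-2-yl)hex-4-enoate | CC(C)=CCCC(=C)[C@H](CC(=O)OCC)/C(C)=C/CO | intermediate
17 | ethyl (3S,4E)-4-methyl-3-(6-methylhepta-1,5-dien-2-yl)-6-oxohex-4-enoate | CC(C)=CCCC(=C)[C@H](CC(=O)OCC)/C(C)=C/C=O | intermediate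
18 | monocyclic aldehyde (ring B closed): cyclohexane with 8(17)-methylidene, 9β-CH2CO2Et, 10β-CH3, 10α-CH2CHO and equatorial isopropenyl on C5 (5α-H) | C=C1CC[C@@H](C(C)=C)[C@](C)(CC=O)[C@H]1CC(=O)OCC | intermediate
19 | ethyl 2β-hydroxy-13,14,15,16,18-pentanorlabda-4(19),8(17)-dien-12-oate (trans-decalin, 5α-H, 9α-H, 10β-CH3) | C=C1CC[C@H]2C(=C)C[C@@H](O)C[C@]2(C)[C@H]1CC(=O)OCC | intermediate
20 | ethyl 4β,19-epoxy-2β-hydroxy-13,14,15,16,18-pentanorlabd-8(17)-en-12-oate | C=C1CC[C@H]2[C@]3(CO3)C[C@@H](O)C[C@]2(C)[C@H]1CC(=O)OCC | intermediate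
21 | ethyl 4β,19-epoxy-2α-(4-methoxyphenoxy)-13,14,15,16,18-pentanorlabd-8(17)-en-12-oate | C=C1CC[C@H]2[C@]3(CO3)C[C@H](Oc4ccc(OC)cc4)C[C@]2(C)[C@H]1CC(=O)OCC | intermediate
22 | ethyl 2α-(4-methoxyphenoxy)-19-oxo-13,14,15,16,18-pentanorlabd-8(17)-en-12-oate (C4 epimers) | C=C1CC[C@H]2C(C=O)C[C@H](Oc3ccc(OC)cc3)C[C@]2(C)[C@H]1CC(=O)OCC | intermediate
23 | potassium C4(19)-enolate of 22 | C=C1CC[C@H]2C(=C[O-])C[C@H](Oc3ccc(OC)cc3)C[C@]2(C)[C@H]1CC(=O)OCC.[K+] | intermediate
24 | ethyl 2α-(4-methoxyphenoxy)-19-oxo-13,14,15,16-tetranorlabd-8(17)-en-12-oate (4α-CH3, 4β-CHO) | C=C1CC[C@H]2[C@@](C)(C=O)C[C@H](Oc3ccc(OC)cc3)C[C@]2(C)[C@H]1CC(=O)OCC | intermediate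
25 | 2α-(4-methoxyphenoxy)-13,14,15,16-tetranorlabd-8(17)-ene-12,19-diol | C=C1CC[C@H]2[C@@](C)(CO)C[C@H](Oc3ccc(OC)cc3)C[C@]2(C)[C@H]1CCO | intermediate
26 | 2α-(4-methoxyphenoxy)-13,14,15,16-tetranorlabd-8(17)-ene-7α,12,19-triol | C=C1[C@H](O)C[C@H]2[C@@](C)(CO)C[C@H](Oc3ccc(OC)cc3)C[C@]2(C)[C@H]1CCO | intermediate
27 | 12-iodo-2α-(4-methoxyphenoxy)-13,14,15,16-tetranorlabd-8(17)-ene-7α,19-diol | C=C1[C@H](O)C[C@H]2[C@@](C)(CO)C[C@H](Oc3ccc(OC)cc3)C[C@]2(C)[C@H]1CCI | intermediate
28 | 12-iodo-2α-(4-methoxyphenoxy)-13,14,15,16-tetranorlabd-8(17)-ene-7α,19-diyl diacetate | C=C1[C@H](OC(C)=O)C[C@H]2[C@@](C)(COC(C)=O)C[C@H](Oc3ccc(OC)cc3)C[C@]2(C)[C@H]1CCI | intermediate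
29 | but-2-yn-1-ol | CC#CCO | starting material
30 | sodium cyclic (Z)-alkenylalanate from 29 (aluminium on C3, bound to the C1 oxygen, two 2-methoxyethoxy ligands) | C/C(=C/CO1)[Al-]1(OCCOC)OCCOC.[Na+] | intermediate
31 | (2Z)-3-iodobut-2-en-1-ol | C/C(I)=C/CO | intermediate
32 | (2Z)-3-iodobut-2-en-1-yl acetate | C/C(I)=C/COC(C)=O | intermediate
33 | alkylzinc iodide from 28 (C12–ZnI) | C=C1[C@H](OC(C)=O)C[C@H]2[C@@](C)(COC(C)=O)C[C@H](Oc3ccc(OC)cc3)C[C@]2(C)[C@H]1CC[Zn]I | intermediate
34 | (13Z)-2α-(4-methoxyphenoxy)labda-8(17),13-diene-7α,15,19-triyl triacetate | C=C1[C@H](OC(C)=O)C[C@H]2[C@@](C)(COC(C)=O)C[C@H](Oc3ccc(OC)cc3)C[C@]2(C)[C@H]1CC/C(C)=C\COC(C)=O | intermediate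
35 | (13Z)-2α-hydroxylabda-8(17),13-diene-7α,15,19-triyl triacetate (CNP0139627.2) | C=C1[C@H](OC(C)=O)C[C@H]2[C@@](C)(COC(C)=O)C[C@H](O)C[C@]2(C)[C@H]1CC/C(C)=C\COC(C)=O | target

**Summary**
Total step count: 21. Longest linear sequence: 19 steps (steps 1–17, 20, 21); steps 18–19 make the side-chain fragment.

**Steps most likely to fail**

Step 9 (proposed new method). The first ene reaction may stall because a β,β-disubstituted enal is a weak enophile, the zwitterion may collapse to a cyclobutane or a dihydropyran instead of transferring hydrogen, or the ring fusion may form without facial control. The fallback uses known reactions and sets out from allylic alcohol 16. BF3·OEt2 in CH2Cl2 at −78 °C would ionise 16 to the allyl cation, and the trisubstituted alkene would attack its tertiary terminus C10 (cation–olefin cyclisation); loss of a methyl proton would give the vinyl isopropenyl cyclohexane F1. Aldehyde-selective Wacker oxidation of the monosubstituted vinyl group (PdCl2(PhCN)2, CuCl2, AgNO2, O2, t-BuOH/MeNO2) would give aldehyde 18, now isolated. Me2AlCl would then effect only the well-precedented type 2 carbonyl-ene closure of ring A, and the route is rejoined at 19.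

Step 11. The axial alkoxyphosphonium ion may undergo E2 elimination faster than it is displaced by the weakly nucleophilic phenoxide. The fallback sets out from 20. Mitsunobu inversion with 4-nitrobenzoic acid, the standard acid for hindered alcohols, would give the 2α-ester F2, and ethanolysis (K2CO3, EtOH) would give the 2α-alcohol F3. The aryl ether would then be made at the aryl carbon with retention at C2 by copper-catalysed O-arylation with 4-iodoanisole (CuI, 3,4,7,8-tetramethyl-1,10-phenanthroline, Cs2CO3, toluene, 80 °C), returning to 21.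

Step 20. Zerovalent palladium may ionise one of the two allylic acetates, and the resulting allyl complex would be reduced or alkylated by the organozinc. The fallback keeps all acetates out of the coupling and sets out from iodo diol 27 and vinyl iodide alcohol 31. Compound 27 would be silylated (Et3SiOTf, 2,6-lutidine) to the bis(triethylsilyl) ether F4, and 31 (t-BuMe2SiCl, imidazole) to the silyl ether F5. Zinc insertion into F4 would give the alkylzinc iodide F6, and Negishi coupling with F5 the tris-silyl ether F7. HF·pyridine would remove all three silyl groups to give the triol F8, and one acetylation (Ac2O, Et3N, DMAP) would return to 34.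

**Further compounds**
F1 | step 9 | ethyl ester of the cyclohexane with 8(17)-methylidene, 9β-CH2CO2Et, 10β-CH3, 10α-vinyl and equatorial isopropenyl on C5 | C=C1CC[C@@H](C(C)=C)[C@](C)(C=C)[C@H]1CC(=O)OCC
F2 | step 11 | ethyl 4β,19-epoxy-2α-(4-nitrobenzoyloxy)-13,14,15,16,18-pentanorlabd-8(17)-en-12-oate | C=C1CC[C@H]2[C@]3(CO3)C[C@H](OC(=O)c4ccc(cc4)[N+](=O)[O-])C[C@]2(C)[C@H]1CC(=O)OCC
F3 | step 11 | ethyl 4β,19-epoxy-2α-hydroxy-13,14,15,16,18-pentanorlabd-8(17)-en-12-oate | C=C1CC[C@H]2[C@]3(CO3)C[C@H](O)C[C@]2(C)[C@H]1CC(=O)OCC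
F4 | step 20 | 12-iodo-2α-(4-methoxyphenoxy)-7α,19-bis(triethylsilyloxy)-13,14,15,16-tetranorlabd-8(17)-ene | C=C1[C@H](O[Si](CC)(CC)CC)C[C@H]2[C@@](C)(CO[Si](CC)(CC)CC)C[C@H](Oc3ccc(OC)cc3)C[C@]2(C)[C@H]1CCI
F5 | step 20 | tert-butyl{[(2Z)-3-iodobut-2-en-1-yl]oxy}dimethylsilane | C/C(I)=C/CO[Si](C)(C)C(C)(C)C
F6 | step 20 | alkylzinc iodide from F4 (C12–ZnI) | C=C1[C@H](O[Si](CC)(CC)CC)C[C@H]2[C@@](C)(CO[Si](CC)(CC)CC)C[C@H](Oc3ccc(OC)cc3)C[C@]2(C)[C@H]1CC[Zn]I
F7 | step 20 | (13Z)-15-(tert-butyldimethylsilyloxy)-2α-(4-methoxyphenoxy)-7α,19-bis(triethylsilyloxy)labda-8(17),13-diene | C=C1[C@H](O[Si](CC)(CC)CC)C[C@H]2[C@@](C)(CO[Si](CC)(CC)CC)C[C@H](Oc3ccc(OC)cc3)C[C@]2(C)[C@H]1CC/C(C)=C\CO[Si](C)(C)C(C)(C)C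
F8 | step 20 | (13Z)-2α-(4-methoxyphenoxy)labda-8(17),13-diene-7α,15,19-triol | C=C1[C@H](O)C[C@H]2[C@@](C)(CO)C[C@H](Oc3ccc(OC)cc3)C[C@]2(C)[C@H]1CC/C(C)=C\CO
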